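**Strategy**

Ring numbering: C1 (C=O), C2 (CMe2), C3 (CH), C4 (C(OH)Me), C5, C6 (CH2). Ketone C1 and carbinol C4 are 1,4-related, so each of the ring bonds C5–C6 and C2–C3 joins a ketone α-carbon to a carbinol α-carbon; a ketone α,α′-bis-nucleophile and an epoxide as reversed-polarity partner fit this pattern. In one flask the α′-dienolate of 3-methylbut-3-en-2-one is alkylated by a cis-epoxy triflate (C5–C6); conjugate hydride addition then unmasks the tetrasubstituted enolate, which opens the epoxide at its secondary carbon (C2–C3, inversion). The triflate derives from (R)-linalool (side-chain carbinol); a Sharpless epoxidation sets both ring stereocentres. Umbelliferone is attached last.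

Key step: step 7

Assumption: commercial (R)-(−)-linalool of high enantiomeric purity is the source of the side-chain stereocentre; 3-methylbut-3-en-2-one and umbelliferone are bought.

**Route**

Step 1
Reactants: 1 (R)-(−)-linalool
Product: 3 (3R)-3,7-dimethyloct-6-ene-1,3-diol, via B-alkyl-9-BBN adduct 2 (not isolated)
Conditions: 9-borabicyclo[3.3.1]nonane (2.2 equiv), THF, 0 °C to rt; then NaOH (aq.), H2O2, 0 °C to rt
Reagents that add atoms: hydrogen peroxide, OO
Why: Brown hydroboration–oxidation; the bulky borane should add to the monosubstituted vinyl group much faster than to the trisubstituted alkene and place boron on the terminal carbon, and the carbinol stereocentre is not touched.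

Step 2
Reactants: 3 (3R)-3,7-dimethyloct-6-ene-1,3-diol
Product: 4 (4R)-2,2,4-trimethyl-4-(4-methylpent-3-en-1-yl)-1,3-dioxane
Conditions: 2,2-dimethoxypropane, pyridinium p-toluenesulfonate (cat.), CH2Cl2, rt
Reagents that add atoms: 2,2-dimethoxypropane, COC(C)(C)OC
Why: Acid-catalysed transacetalisation (acetonide formation) of the 1,3-diol should give the six-membered dioxane, which masks both hydroxyls against the organolithium, hydride and enolate steps that follow.

Step 3
Reactants: 4 (4R)-2,2,4-trimethyl-4-(4-methylpent-3-en-1-yl)-1,3-dioxane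
Product: 6 3-[(4R)-2,2,4-trimethyl-1,3-dioxan-4-yl]propanal, via ozonide 5 (not isolated)
Conditions: O3, CH2Cl2, −78 °C; then PPh3, −78 °C to rt
Reagents that add atoms: ozone, [O-][O+]=O
Why: Ozonolysis with reductive work-up should cleave the only C=C bond to the aldehyde; the acetal and the stereocentre are inert.

Step 4
Reactants: 6 3-[(4R)-2,2,4-trimethyl-1,3-dioxan-4-yl]propanal
Product: 9 (2Z)-2-methyl-5-[(4R)-2,2,4-trimethyl-1,3-dioxan-4-yl]pent-2-en-1-ol, via lithiobetaine 7 (not isolated), via β-oxido ylide 8 (not isolated)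
Conditions: EtPPh3Br, n-butyllithium, THF, 0 °C; 6, −78 °C; n-butyllithium, −78 to −25 °C; (CH2O)n, 0 °C to rt; H2O
Reagents that add atoms: ethyltriphenylphosphonium bromide, CC[P+](c1ccccc1)(c1ccccc1)c1ccccc1.[Br-]; paraformaldehyde (as formaldehyde), C=O
Why: Wittig–Schlosser β-oxido ylide hydroxymethylation (SCOOPY type): the lithiobetaine is deprotonated to the β-oxido ylide, which adds formaldehyde and expels the oxygen of the first aldehyde, so that CH2OH should end up cis to the chain, giving the (Z)-2-methylallylic alcohol.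

Step 5
Reactants: 9 (2Z)-2-methyl-5-[(4R)-2,2,4-trimethyl-1,3-dioxan-4-yl]pent-2-en-1-ol
Product: 10 [(2S,3R)-2-methyl-3-{2-[(4R)-2,2,4-trimethyl-1,3-dioxan-4-yl]ethyl}oxiran-2-yl]methanol
Conditions: Ti(OiPr)4 (10 mol%), L-(+)-diethyl tartrate (12 mol%), tBuOOH, 4 Å molecular sieves, CH2Cl2, −20 °C
Reagents that add atoms: tert-butyl hydroperoxide, CC(C)(C)OO
Why: Katsuki–Sharpless asymmetric epoxidation; with L-(+)-tartrate a (Z)-allylic alcohol should give the (2S,3R)-epoxy alcohol (the sense known for nerol), so reagent control sets both future ring stereocentres regardless of the remote dioxane centre.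

Step 6
Reactants: 10 [(2S,3R)-2-methyl-3-{2-[(4R)-2,2,4-trimethyl-1,3-dioxan-4-yl]ethyl}oxiran-2-yl]methanol
Product: 11 [(2S,3R)-2-methyl-3-{2-[(4R)-2,2,4-trimethyl-1,3-dioxan-4-yl]ethyl}oxiran-2-yl]methyl trifluoromethanesulfonate
Conditions: Tf2O, 2,6-lutidine, CH2Cl2, −78 °C; cold aqueous work-up, used at once
Reagents that add atoms: trifluoromethanesulfonic anhydride, O=S(=O)(OS(=O)(=O)C(F)(F)F)C(F)(F)F
Why: Sulfonylation of the primary alcohol at low temperature; the hindered pyridine base takes up triflic acid, so epoxide and acetal should survive.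

Step 7
Reactants: 11 [(2S,3R)-2-methyl-3-{2-[(4R)-2,2,4-trimethyl-1,3-dioxan-4-yl]ethyl}oxiran-2-yl]methyl trifluoromethanesulfonate; 12 3-methylbut-3-en-2-one
Product: 16 (3R,4S)-4-hydroxy-2,2,4-trimethyl-3-{2-[(4R)-2,2,4-trimethyl-1,3-dioxan-4-yl]ethyl}cyclohexan-1-one, via lithium dienolate 13 (not isolated), via epoxy enone 14 (not isolated), via tetrasubstituted lithium enolate 15 (not isolated)
Conditions: lithium diisopropylamide, 12, THF, −78 °C; 11, −78 to −40 °C; then lithium tri-sec-butylborohydride, −78 °C, warm to 45 °C; H2O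
Reagents that add atoms: none
Why: Lithium diisopropylamide removes a proton from the acetyl methyl of 12, the only acidic site, and the carbon terminus of the cross-conjugated dienolate 13 displaces the primary, oxirane-activated triflate of 11 by SN2 (ketone enolate C-alkylation), which forms the C5–C6 bond and gives 14. Lithium tri-sec-butylborohydride then adds hydride to the unsubstituted terminus of the isopropenyl ketone (conjugate reduction, the first half of a reductive enone alkylation), so that the second geminal methyl group appears and the tetrasubstituted enolate 15 is formed regiospecifically, with no base left that could enolise C6. On warming, C2 of 15 should open the oxirane at its secondary carbon, a 6-(enolendo)-exo-tet C-alkylation that is 6-endo with respect to the epoxide, as in the Stork epoxynitrile cyclisation; this closes the cyclohexanone ring through the C2–C3 bond. The new stereocentre C3 is fixed by SN2 inversion at the epoxide carbon, and C4 keeps the C–O bond and configuration set in step 5, so the cis relation of side chain and hydroxyl follows from the Z-geometry of 9. The step needs C- over O-alkylation (lithium enolates in THF), attack at the secondary instead of the fully substituted oxirane carbon (the 5-exo alternative would join two quaternary carbons) and 1,4- over 1,2-hydride delivery (β-unsubstituted enone, bulky hydride); the acetal protects both side-chain hydroxyls from the bases.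

Step 8
Reactants: 16 (3R,4S)-4-hydroxy-2,2,4-trimethyl-3-{2-[(4R)-2,2,4-trimethyl-1,3-dioxan-4-yl]ethyl}cyclohexan-1-one
Product: 17 (3R,4S)-3-[(3R)-3,5-dihydroxy-3-methylpentyl]-4-hydroxy-2,2,4-trimethylcyclohexan-1-one
Conditions: AcOH/THF/H2O (3:1:1), rt
Reagents that add atoms: none
Why: Acid-catalysed acetal hydrolysis; the tertiary alcohols and the ketone should be stable to dilute acetic acid at room temperature, and no stereocentre is involved.

Step 9
Reactants: 17 (3R,4S)-3-[(3R)-3,5-dihydroxy-3-methylpentyl]-4-hydroxy-2,2,4-trimethylcyclohexan-1-one; 18 umbelliferone (7-hydroxy-2H-chromen-2-one)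
Product: 19 7-{[(3R)-3-hydroxy-5-[(1R,2S)-2-hydroxy-2,6,6-trimethyl-5-oxocyclohexyl]-3-methylpentyl]oxy}-2H-chromen-2-one
Conditions: PPh3, diisopropyl azodicarboxylate, THF, 0 °C to rt
Reagents that add atoms: none
Why: Mitsunobu etherification; only the primary alcohol should form the alkoxyphosphonium ion, which the acidic phenol displaces, while the two tertiary alcohols and the ketone do not react.

**Compound list**

1 | (R)-(−)-linalool, (3R)-3,7-dimethylocta-1,6-dien-3-ol | CC(C)=CCC[C@@](C)(O)C=C | starting material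
2 | (3S)-1-(9-borabicyclo[3.3.1]nonan-9-yl)-3,7-dimethyloct-6-en-3-ol | CC(C)=CCC[C@@](C)(O)CCB1C2CCCC1CCC2 | intermediate
3 | (3R)-3,7-dimethyloct-6-ene-1,3-diol | CC(C)=CCC[C@@](C)(O)CCO | intermediate
4 | (4R)-2,2,4-trimethyl-4-(4-methylpent-3-en-1-yl)-1,3-dioxane | CC(C)=CCC[C@]1(C)CCOC(C)(C)O1 | intermediate
5 | 3,3-dimethyl-5-{2-[(4R)-2,2,4-trimethyl-1,3-dioxan-4-yl]ethyl}-1,2,4-trioxolane (ozonide) | CC1(C)OOC(CC[C@]2(C)CCOC(C)(C)O2)O1 | intermediate
6 | 3-[(4R)-2,2,4-trimethyl-1,3-dioxan-4-yl]propanal | O=CCC[C@]1(C)CCOC(C)(C)O1 | intermediate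
7 | lithiobetaine, {3-oxido-5-[(4R)-2,2,4-trimethyl-1,3-dioxan-4-yl]pentan-2-yl}(triphenyl)phosphonium | CC([P+](c1ccccc1)(c1ccccc1)c1ccccc1)C([O-])CC[C@]1(C)CCOC(C)(C)O1 | intermediate
8 | β-oxido ylide, lithium 5-[(4R)-2,2,4-trimethyl-1,3-dioxan-4-yl]-2-(triphenyl-λ5-phosphanylidene)pentan-3-olate | [Li+].CC(=P(c1ccccc1)(c1ccccc1)c1ccccc1)C([O-])CC[C@]1(C)CCOC(C)(C)O1 | intermediate
9 | (2Z)-2-methyl-5-[(4R)-2,2,4-trimethyl-1,3-dioxan-4-yl]pent-2-en-1-ol | OC/C(C)=C\CC[C@]1(C)CCOC(C)(C)O1 | intermediate
10 | [(2S,3R)-2-methyl-3-{2-[(4R)-2,2,4-trimethyl-1,3-dioxan-4-yl]ethyl}oxiran-2-yl]methanol | OC[C@]1(C)O[C@@H]1CC[C@]2(C)CCOC(C)(C)O2 | intermediate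
11 | [(2S,3R)-2-methyl-3-{2-[(4R)-2,2,4-trimethyl-1,3-dioxan-4-yl]ethyl}oxiran-2-yl]methyl trifluoromethanesulfonate | FC(F)(F)S(=O)(=O)OC[C@]1(C)O[C@@H]1CC[C@]2(C)CCOC(C)(C)O2 | intermediate
12 | 3-methylbut-3-en-2-one | CC(=O)C(C)=C | starting material
13 | lithium 3-methylbuta-1,3-dien-2-olate | [Li+].[O-]C(=C)C(C)=C | intermediate
14 | 2-methyl-5-[(2S,3R)-2-methyl-3-{2-[(4R)-2,2,4-trimethyl-1,3-dioxan-4-yl]ethyl}oxiran-2-yl]pent-1-en-3-one | C=C(C)C(=O)CC[C@]1(C)O[C@@H]1CC[C@]2(C)CCOC(C)(C)O2 | intermediate
15 | lithium 2-methyl-5-[(2S,3R)-2-methyl-3-{2-[(4R)-2,2,4-trimethyl-1,3-dioxan-4-yl]ethyl}oxiran-2-yl]pent-2-en-3-olate | [Li+].CC(C)=C([O-])CC[C@]1(C)O[C@@H]1CC[C@]2(C)CCOC(C)(C)O2 | intermediate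
16 | (3R,4S)-4-hydroxy-2,2,4-trimethyl-3-{2-[(4R)-2,2,4-trimethyl-1,3-dioxan-4-yl]ethyl}cyclohexan-1-one | CC1(C)C(=O)CC[C@](C)(O)[C@@H]1CC[C@]2(C)CCOC(C)(C)O2 | intermediate
17 | (3R,4S)-3-[(3R)-3,5-dihydroxy-3-methylpentyl]-4-hydroxy-2,2,4-trimethylcyclohexan-1-one | CC1(C)C(=O)CC[C@](C)(O)[C@@H]1CC[C@@](C)(O)CCO | intermediate
18 | umbelliferone (7-hydroxy-2H-chromen-2-one) | Oc1ccc2ccc(=O)oc2c1 | starting material
19 | 7-{[(3R)-3-hydroxy-5-[(1R,2S)-2-hydroxy-2,6,6-trimethyl-5-oxocyclohexyl]-3-methylpentyl]oxy}-2H-chromen-2-one | CC1(C)C(=O)CC[C@](C)(O)[C@@H]1CC[C@@](C)(O)CCOc1ccc2ccc(=O)oc2c1 | target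

**Step count and risks**

Total steps: 9. Longest linear sequence: 9 steps (1 to 19); 12 and 18 are bought and enter in steps 7 and 9.

Step 7 (highest risk). The closure joins a fully substituted enolate carbon to an oxirane carbon that sits next to another quaternary carbon. The boron-complexed enolate may therefore react too slowly, so that O-alkylation to a cyclic enol ether or plain protonation on work-up takes over. 1,2-Reduction of the enone and O-alkylation of the dienolate by the triflate are further leaks. The fallback sets out from 11 and builds the two bonds stepwise with a carboxyl-activated nucleophile. Triflate 11 would C-alkylate the sodium enolate of methyl 4-methyl-3-oxopentanoate (NaH, THF/DMF, 0 °C) to give methyl 4-methyl-2-{[(2S,3R)-2-methyl-3-{2-[(4R)-2,2,4-trimethyl-1,3-dioxan-4-yl]ethyl}oxiran-2-yl]methyl}-3-oxopentanoate F1. Its dianion (lithium diisopropylamide, 2.2 equiv, THF, −78 °C to rt) carries a much more nucleophilic γ-carbon than a simple enolate. That carbon should open the oxirane in the same 6-endo sense to give methyl (4R,5S)-5-hydroxy-3,3,5-trimethyl-2-oxo-4-{2-[(4R)-2,2,4-trimethyl-1,3-dioxan-4-yl]ethyl}cyclohexane-1-carboxylate F2. Saponification and decarboxylation (LiOH, THF/H2O, then acidification to pH 5 and gentle warming) would return to 16.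

Step 4. The ring configuration rests on the Z-geometry made here. Premature collapse of the lithiobetaine to the simple ethylidene olefin, or equilibration of the β-oxido ylide before formaldehyde capture, would lower conversion or erode the geometry. The fallback sets out from 6. A Still–Gennari olefination (ethyl 2-[bis(2,2,2-trifluoroethoxy)phosphoryl]propanoate, KN(SiMe3)2, 18-crown-6, THF, −78 °C) should give ethyl (2Z)-2-methyl-5-[(4R)-2,2,4-trimethyl-1,3-dioxan-4-yl]pent-2-enoate F3. Reduction with diisobutylaluminium hydride (CH2Cl2, −78 °C) would come back to 9.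

Step 5. Cis-trisubstituted allylic alcohols are the least selective substrate class for the titanium–tartrate catalyst. Slow turnover and incomplete facial selectivity would give a second epoxide that differs from 10 only at centres remote from the dioxane and would be hard to remove. The fallback sets out from 9 and reaches 10 directly by a Shi epoxidation. It uses the enantiomer of the fructose-derived ketone that the spiro transition-state model assigns to the required face, with KHSO5 in K2CO3-buffered MeCN/dimethoxymethane/H2O at 0 °C. Selectivity then does not depend on alkoxide binding to a metal; no further compound is made (F0).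

Further compounds
F1 | step 7 | methyl 4-methyl-2-{[(2S,3R)-2-methyl-3-{2-[(4R)-2,2,4-trimethyl-1,3-dioxan-4-yl]ethyl}oxiran-2-yl]methyl}-3-oxopentanoate | COC(=O)C(C[C@]1(C)O[C@@H]1CC[C@]2(C)CCOC(C)(C)O2)C(=O)C(C)C
F2 | step 7 | methyl (4R,5S)-5-hydroxy-3,3,5-trimethyl-2-oxo-4-{2-[(4R)-2,2,4-trimethyl-1,3-dioxan-4-yl]ethyl}cyclohexane-1-carboxylate | COC(=O)C1C[C@](C)(O)[C@H](CC[C@]2(C)CCOC(C)(C)O2)C(C)(C)C1=O
F3 | step 4 | ethyl (2Z)-2-methyl-5-[(4R)-2,2,4-trimethyl-1,3-dioxan-4-yl]pent-2-enoate | CCOC(=O)/C(C)=C\CC[C@]1(C)CCOC(C)(C)O1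
F0 | step 5 | none | none
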